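Numbering: cyclohexane ring C1–C6 (C1 bears C7; C2 and C3 bear acyloxy groups; C4–C5 is the ring epoxide), C7=C14 is the exocyclic methylene, C8–C11 the side chain. The route rests on disconnecting C7–C8. The feature exploited is the 1,1-disubstituted allylic carbinol C14=C7–C8–O, an oxidised α-substituted allylboronate: in one flask, lithiation–borylation unites an (R)-α-lithiated homoprenyl carbamate (C8–C11, sparteine-controlled) with a ring-bound alkenyl pinacol boronate made from (S)-carvone; a stereospecific 1,2-metallate shift forges C7–C8 and fixes C8, and oxidation turns C–B into C–O. Desilylation, triple angeloylation and Shi epoxidation of C10=C11 finish.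

Key step: step 10

Remark on the chemistry: (S)-(+)-carvone, 4-methylpent-3-en-1-ol, (+)-sparteine and the D-fructose-derived Shi ketone are taken as commercially available; the numbering above is used for all intermediates, the isopropenyl methylene of carvone being excised as formaldehyde in step 6 and its former methyl becoming C14.

Step 1
Reactants: 1 (S)-(+)-carvone
Product: 4 trans-6-hydroxycarvone, via silyl dienol ether 2 (not isolated), via silyloxy ketone 3 (not isolated)
Conditions: LiN(iPr)2, Me3SiCl, THF, −78 °C; then mCPBA, NaHCO3, CH2Cl2, −20 to 0 °C; then 1 M HCl, THF, 0 °C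
Reagents that add atoms: mCPBA (OOC(=O)c1cccc(Cl)c1); Me3SiCl (C[Si](C)(C)Cl)
Why: Rubottom oxidation, in which the kinetic cross-conjugated trimethylsilyl dienol ether 2 is epoxidised by the peracid (the source of the C2 oxygen) at its electron-rich enol ether bond on the face anti to the adjacent C1 isopropenyl group, so that after silyl migration to 3 and hydrolytic loss of the silyl group the new C2 hydroxyl stands trans to that group.

Step 2
Reactants: 4 trans-6-hydroxycarvone
Product: 5 cis-6-(4-nitrobenzoyloxy)carvone
Conditions: 4-O2NC6H4CO2H, PPh3, DIAD, toluene, 0 °C to rt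
Reagents that add atoms: 4-nitrobenzoic acid (OC(=O)c1ccc(cc1)[N+](=O)[O-])
Why: Mitsunobu reaction, in which the equatorial α-ketol oxygen is activated as an oxyphosphonium ion and displaced by the carboxylate in an SN2 process accelerated by the neighbouring carbonyl, inverting C2 so that its oxygen becomes cis to the C1 substituent.

Step 3
Reactants: 5 cis-6-(4-nitrobenzoyloxy)carvone
Product: 7 all-cis diol, via hydroxy ester 6 (not isolated)
Conditions: NaBH4, CeCl3·7H2O, MeOH, −40 °C; then K2CO3, MeOH, rt
Reagents that add atoms: none
Why: Luche 1,2-reduction followed by in situ methanolysis, in which hydride adds to the C3 carbonyl along the axial trajectory anti to the pseudoaxial C2 acyloxy group and to the C1 substituent, placing the C3 hydroxyl cis to both neighbours, before the activated 4-nitrobenzoate is transesterified away.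

Step 4
Reactants: 7 all-cis diol
Product: 8 all-cis epoxy diol
Conditions: VO(acac)2 (cat.), tBuOOH, CH2Cl2, 0 °C to rt
Reagents that add atoms: tert-butyl hydroperoxide (CC(C)(C)OO)
Why: Hydroxyl-directed vanadium-catalysed epoxidation, in which the allylic C3 alkoxide bound to vanadium delivers the peroxide oxygen to the trisubstituted C4=C5 bond on its own face to give the cis-epoxy alcohol, while the less electron-rich isopropenyl group, only homoallylic to the C2 hydroxyl, should react far more slowly.

Step 5
Reactants: 8 all-cis epoxy diol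
Product: 9 bis(triethylsilyl) ether
Conditions: Et3SiCl, imidazole, DMAP (cat.), DMF, rt to 40 °C
Reagents that add atoms: chlorotriethylsilane (CC[Si](Cl)(CC)CC)
Why: Silyl ether formation on both secondary hydroxyls, chosen because triethylsilyl ethers tolerate ozone, amide bases and organolithium reagents and are later removed by fluoride without the acid that would endanger the epoxide.

Step 6
Reactants: 9 bis(triethylsilyl) ether
Product: 11 methyl ketone, via ozonide 10 (not isolated)
Conditions: O3, CH2Cl2, −78 °C; then Me2S, −78 °C to rt
Reagents that add atoms: ozone ([O-][O+]=O)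
Why: Ozonolysis with reductive work-up, which cleaves the isopropenyl group (the only alkene left) to the C7 methyl ketone under neutral conditions that should not epimerise the now enolisable C1.

Step 7
Reactants: 11 methyl ketone
Product: 13 enol triflate, via potassium enolate 12 (not isolated)
Conditions: KN(SiMe3)2, THF, −78 °C (ketone added to base); then PhNTf2, −78 to 0 °C
Reagents that add atoms: N-phenylbis(trifluoromethanesulfonimide) (FC(F)(F)S(=O)(=O)N(c1ccccc1)S(=O)(=O)C(F)(F)F); KN(SiMe3)2 (C[Si](C)(C)[N-][Si](C)(C)C.[K+])
Why: Kinetic enolisation and O-triflation, in which the bulky amide base removes a proton from the exposed methyl group (the future C14) and not from the hindered C1 methine, so that potassium enolate 12 is trapped on oxygen as the terminal enol triflate without loss of the C1 configuration or elimination of the C2 silyloxy group.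

Step 8
Reactants: 13 enol triflate
Product: 14 alkenyl pinacol boronate
Conditions: B2pin2, PdCl2(PPh3)2 (cat.), PPh3, KOPh, toluene, 50 °C
Reagents that add atoms: bis(pinacolato)diboron (CC1(C)OB(OC1(C)C)B1OC(C)(C)C(C)(C)O1)
Why: Miyaura borylation, in which oxidative addition of the alkenyl triflate to zerovalent palladium, phenoxide-assisted transmetalation with the diboron reagent and reductive elimination give the 1-substituted alkenyl boronate with the epoxide and silyl ethers untouched.

Step 9
Reactants: 15 4-methylpent-3-en-1-ol
Product: 16 homoprenyl N,N-diisopropylcarbamate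
Conditions: iPr2NCOCl, Et3N, CH2Cl2, reflux
Reagents that add atoms: N,N-diisopropylcarbamoyl chloride (CC(C)N(C(C)C)C(Cl)=O)
Why: Carbamoylation of a primary alcohol by acyl substitution, installing the group that later directs and stabilises α-lithiation at C8 and serves as the leaving group.

Step 10
Reactants: 14 alkenyl pinacol boronate; 16 homoprenyl N,N-diisopropylcarbamate
Product: 20 (S)-allylic alcohol bis(triethylsilyl) ether, via lithiated carbamate 17 (not isolated), via boronate complex 18 (not isolated), via allylic boronate 19 (not isolated)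
Conditions: 16, sBuLi, (+)-sparteine, Et2O, −78 °C; then 14, −78 °C; then warm to reflux; then NaOH, H2O2, THF, 0 °C
Reagents that add atoms: hydrogen peroxide (OO); sec-butyllithium (CCC(C)[Li])
Why: sBuLi/(+)-sparteine removes the pro-R hydrogen at C8 of 16 to give the configurationally stable (R)-lithio carbamate 17, which adds to boron of 14 with retention to form the lithium ate complex 18; on warming, the alkenyl carbon C7 migrates from boron to C8 anti-periplanar to the departing carbamate (inversion at C8), forging the C7–C8 bond in allylic boronate 19, whose C–B bond is oxidised by hydrogen peroxide with retention to the C8–O bond of 20. The closest known reaction type is the lithiation–borylation (Matteson-type 1,2-metallate rearrangement) of sparteine-derived lithiated carbamates with alkenyl pinacol boronates, giving α-substituted allylic boronates and then allylic alcohols. No ring is closed. The only new stereocenter, C8, is set as S purely by the sparteine enantiomer through the retention–inversion–retention sequence, independently of the ring stereocenters. The step needs attack at boron in preference to the epoxide and silyl ethers, which the high electrophilicity of the boronate at −78 °C secures, migration of carbon instead of a pinacol oxygen, which the high migratory aptitude of the alkenyl group secures, and no 1,3-borotropic shift before oxidation, which the pinacol ester and the cold oxidative work-up secure.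

Step 11
Reactants: 20 (S)-allylic alcohol bis(triethylsilyl) ether
Product: 21 triol
Conditions: Bu4NF, THF, 0 °C to rt
Reagents that add atoms: none
Why: Fluoride-mediated desilylation frees the C2 and C3 hydroxyls under non-acidic conditions, and the cis relationship between the C3 oxygen and the epoxide rules out a Payne rearrangement of the alkoxide.

Step 12
Reactants: 21 triol
Product: 22 tris-angelate
Conditions: angelic acid, 2,4,6-Cl3C6H2COCl, Et3N, toluene, rt; then 21, 75 °C
Reagents that add atoms: angelic acid (C/C=C(/C)C(=O)O)
Why: Yamaguchi-type esterification with the preformed mixed anhydride of angelic acid, in which the three secondary hydroxyls attack the less hindered angeloyl carbonyl while the absence of a nucleophilic catalyst and of an acyl chloride of the acid should preserve the Z geometry.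

Step 13
Reactants: 22 tris-angelate
Product: 23 target CNP0258231.4
Conditions: D-fructose-derived Shi ketone (cat.), KHSO5 (as 2KHSO5·KHSO4·K2SO4), K2CO3, Bu4NHSO4, MeCN/CH2(OMe)2/aqueous Na2B4O7 buffer, 0 °C
Reagents that add atoms: KHSO5 ([K+].[O-]S(=O)(=O)OO)
Why: Shi asymmetric epoxidation, in which the chiral dioxirane from the D-fructose-derived ketone transfers oxygen through a spiro transition state to the electron-rich trisubstituted C10=C11 bond only, the catalyst fixing C10 as R, while the 1,1-disubstituted C7=C14 bond flanked by an acyloxy group and the electron-poor angelate double bonds should not react.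

Compound list
1 | (S)-(+)-carvone, (5S)-2-methyl-5-(prop-1-en-2-yl)cyclohex-2-en-1-one | C=C(C)[C@H]1CC=C(C)C(=O)C1 | starting material
2 | kinetic trimethylsilyl dienol ether of 1 (enol ether between C3 and C2, C1 unchanged) | C=C(C)[C@H]1CC=C(C)C(O[Si](C)(C)C)=C1 | intermediate (not isolated)
3 | trans-6-(trimethylsilyloxy)carvone (silyloxy group trans to the isopropenyl group) | C=C(C)[C@H]1CC=C(C)C(=O)[C@@H]1O[Si](C)(C)C | intermediate (not isolated)
4 | trans-6-hydroxycarvone, (5R,6R)-6-hydroxy-2-methyl-5-(prop-1-en-2-yl)cyclohex-2-en-1-one | C=C(C)[C@H]1CC=C(C)C(=O)[C@@H]1O | intermediate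
5 | cis-6-(4-nitrobenzoyloxy)carvone, (1S,6R)-3-methyl-2-oxo-6-(prop-1-en-2-yl)cyclohex-3-en-1-yl 4-nitrobenzoate | C=C(C)[C@H]1CC=C(C)C(=O)[C@H]1OC(=O)c1ccc(cc1)[N+](=O)[O-] | intermediate
6 | all-cis hydroxy ester: 2-hydroxy-3-methyl-6-(prop-1-en-2-yl)cyclohex-3-en-1-yl 4-nitrobenzoate, with OH, ester and isopropenyl on one face | C=C(C)[C@H]1CC=C(C)[C@@H](O)[C@H]1OC(=O)c1ccc(cc1)[N+](=O)[O-] | intermediate (not isolated)
7 | all-cis diol: 3-methyl-6-(prop-1-en-2-yl)cyclohex-3-ene-1,2-diol, both OH cis to the isopropenyl group | C=C(C)[C@H]1CC=C(C)[C@@H](O)[C@H]1O | intermediate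
8 | all-cis epoxy diol: 1-methyl-4-(prop-1-en-2-yl)-7-oxabicyclo[4.1.0]heptane-2,3-diol, with epoxide O, both OH and isopropenyl on one face | C=C(C)[C@H]1C[C@H]2O[C@@]2(C)[C@@H](O)[C@H]1O | intermediate
9 | bis(triethylsilyl) ether of 8 | C=C(C)[C@H]1C[C@H]2O[C@@]2(C)[C@@H](O[Si](CC)(CC)CC)[C@H]1O[Si](CC)(CC)CC | intermediate
10 | secondary ozonide (1,2,4-trioxolane) of 9 | CC1(OOCO1)[C@H]1C[C@H]2O[C@@]2(C)[C@@H](O[Si](CC)(CC)CC)[C@H]1O[Si](CC)(CC)CC | intermediate (not isolated)
11 | methyl ketone: C1-acetyl epoxycyclohexane with C2 and C3 triethylsilyl ethers, all-cis | CC(=O)[C@H]1C[C@H]2O[C@@]2(C)[C@@H](O[Si](CC)(CC)CC)[C@H]1O[Si](CC)(CC)CC | intermediate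
12 | terminal potassium enolate of 11 (C7=C14) | [K+].C=C([O-])[C@H]1C[C@H]2O[C@@]2(C)[C@@H](O[Si](CC)(CC)CC)[C@H]1O[Si](CC)(CC)CC | intermediate (not isolated)
13 | enol triflate: C7 trifluoromethanesulfonate of the C7=C14 enol, ring as in 11 | C=C(OS(=O)(=O)C(F)(F)F)[C@H]1C[C@H]2O[C@@]2(C)[C@@H](O[Si](CC)(CC)CC)[C@H]1O[Si](CC)(CC)CC | intermediate
14 | alkenyl pinacol boronate: pinacolboryl group on C7 of the C7=C14 alkene, ring as in 11 | C=C(B1OC(C)(C)C(C)(C)O1)[C@H]1C[C@H]2O[C@@]2(C)[C@@H](O[Si](CC)(CC)CC)[C@H]1O[Si](CC)(CC)CC | intermediate
15 | 4-methylpent-3-en-1-ol | CC(C)=CCCO | starting material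
16 | 4-methylpent-3-en-1-yl N,N-diisopropylcarbamate | CC(C)=CCCOC(=O)N(C(C)C)C(C)C | intermediate
17 | (R)-1-lithio-4-methylpent-3-en-1-yl N,N-diisopropylcarbamate, (+)-sparteine complex | [Li][C@H](CC=C(C)C)OC(=O)N(C(C)C)C(C)C | intermediate (not isolated)
18 | lithium boronate (ate complex) carrying C7 and C8 on boron | [Li+].C=C([B-]1(OC(C)(C)C(C)(C)O1)[C@H](CC=C(C)C)OC(=O)N(C(C)C)C(C)C)[C@H]1C[C@H]2O[C@@]2(C)[C@@H](O[Si](CC)(CC)CC)[C@H]1O[Si](CC)(CC)CC | intermediate (not isolated)
19 | α-substituted allylic pinacol boronate (boron on C8, C7–C8 bond formed) | C=C([C@H](CC=C(C)C)B1OC(C)(C)C(C)(C)O1)[C@H]1C[C@H]2O[C@@]2(C)[C@@H](O[Si](CC)(CC)CC)[C@H]1O[Si](CC)(CC)CC | intermediate (not isolated)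
20 | (S)-C8 allylic alcohol with C2 and C3 triethylsilyl ethers | C=C([C@H](CC=C(C)C)O)[C@H]1C[C@H]2O[C@@]2(C)[C@@H](O[Si](CC)(CC)CC)[C@H]1O[Si](CC)(CC)CC | intermediate
21 | triol (free hydroxyls on C2, C3 and C8; C8 is S) | C=C([C@H](CC=C(C)C)O)[C@H]1C[C@H]2O[C@@]2(C)[C@@H](O)[C@H]1O | intermediate
22 | tris-angelate with the C10=C11 alkene still present | C=C([C@H](CC=C(C)C)OC(=O)/C(C)=C\C)[C@H]1C[C@H]2O[C@@]2(C)[C@@H](OC(=O)/C(C)=C\C)[C@H]1OC(=O)/C(C)=C\C | intermediate
23 | CNP0258231.4 (tris-angelate diepoxide; C8 is S, C10 is R) | C=C([C@H](C[C@H]1OC1(C)C)OC(=O)/C(C)=C\C)[C@H]1C[C@H]2O[C@@]2(C)[C@@H](OC(=O)/C(C)=C\C)[C@H]1OC(=O)/C(C)=C\C | target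

Total step count: 13
Longest linear sequence: 12 steps (steps 1–8 and 10–13, from (S)-carvone)

Steps most likely to fail

Step 10. Formation of the ate complex on the hindered, α-branched alkenyl boronate may be slow or reversible. In addition, a pinacol oxygen may migrate in competition with C7, or the allylic boronate may undergo a 1,3-borotropic shift before oxidation, eroding both conversion and the C8 configuration. The fallback sets out from enol triflate 13 and alcohol 15 and comes back at 20. Alcohol 15 is oxidised with Dess–Martin periodinane (NaHCO3, CH2Cl2) to 4-methylpent-3-enal F1. F1 is joined to 13 in a Nozaki–Hiyama–Kishi reaction (CrCl2, NiCl2 cat., DMF) to give the allylic alcohol as a mixture of C8 epimers F2. Oxidation of F2 with Dess–Martin periodinane gives the cross-conjugated enone F3. Corey–Bakshi–Shibata reduction of F3 with the (R)-methyl oxazaborolidine and BH3·SMe2 should deliver the (S)-alcohol 20, the α-branched alkenyl group acting as the large substituent.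

Step 2. The oxyphosphonium ion of the hindered α-ketol may be consumed by elimination, or the cis ester may epimerise through enolisation back toward the more stable trans series, so that inversion is incomplete. The fallback sets out from carvone 1 (through its silyl dienol ether 2) and comes back at 5. Bromination of 2 with N-bromosuccinimide (THF, −78 °C) should give trans-6-bromocarvone F4, with bromine anti to the isopropenyl group. SN2 displacement of the α-keto bromide with CsO2CC6H4NO2 in DMF then gives the cis ester 5 with inversion.

Step 12. Three hindered acylations on one molecule may stall at the C3 hydroxyl next to the quaternary epoxide carbon, and prolonged heating may isomerise angelate to tiglate. The fallback sets out from triol 21 and comes back at 22. Esterification with 2-[bis(2,2,2-trifluoroethoxy)phosphoryl]propanoic acid (DCC, DMAP, CH2Cl2) gives the tris(phosphonopropionate) F5. Threefold Still–Gennari olefination (KN(SiMe3)2, 18-crown-6, acetaldehyde, THF, −78 °C) then builds the three Z-configured 2-methylbut-2-enoates of 22.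

Further compounds
F1 | step 10 | 4-methylpent-3-enal | CC(C)=CCC=O
F2 | step 10 | allylic alcohol 20 as a mixture of C8 epimers | C=C(C(O)CC=C(C)C)[C@H]1C[C@H]2O[C@@]2(C)[C@@H](O[Si](CC)(CC)CC)[C@H]1O[Si](CC)(CC)CC
F3 | step 10 | cross-conjugated C8 enone | C=C(C(=O)CC=C(C)C)[C@H]1C[C@H]2O[C@@]2(C)[C@@H](O[Si](CC)(CC)CC)[C@H]1O[Si](CC)(CC)CC
F4 | step 2 | trans-6-bromocarvone | C=C(C)[C@H]1CC=C(C)C(=O)[C@@H]1Br
F5 | step 12 | tris{2-[bis(2,2,2-trifluoroethoxy)phosphoryl]propanoate} of triol 21 | C=C([C@H](CC=C(C)C)OC(=O)C(C)P(=O)(OCC(F)(F)F)OCC(F)(F)F)[C@H]1C[C@H]2O[C@@]2(C)[C@@H](OC(=O)C(C)P(=O)(OCC(F)(F)F)OCC(F)(F)F)[C@H]1OC(=O)C(C)P(=O)(OCC(F)(F)F)OCC(F)(F)F
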